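**Strategy.** Everything rests on cutting the C4–C5 bond of ring B (C1, C2, C3, C4, C5, C9). The handle is the vinylogous acid of ring B: C4 carries oxygen, is sp2, sits on bridgehead C5 and is linked through the C3 methine to the C2 ketone, so it can be traced back to the alkoxy-substituted carbon of an ynone attacked by the C5 enol carbon. In one operation a gold-catalysed 6-endo-dig attack of the ring A silyl enol ether (C9–C5) on a 3-ethoxypropynoyl group on C1 closes ring B, sets C5 and delivers the full C2–C4 oxidation pattern as its ethyl ether. The precursor is an enantiopure ring A enol ether whose quaternary C1 carries the isobutyryl and ethoxypropynoyl groups.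

Key step: step 10

Remark on numbering: bicycle locants are used throughout (C1 isobutyryl bridgehead, C2–C3–C4 enolised diketone bridge, C5 prenyl bridgehead, C6 methylene, C7 prenyl methine, C8 methyl/homoprenyl carbon, C9 bridging ketone, C10 acyl carbonyl); prenyl = 3-methylbut-2-enyl, homoprenyl = 4-methylpent-3-enyl.

Remark on the structures: the descriptors of target 23, precursor 21 and cyclisation product 22 were checked against each other (C1, C7, C8 identical; C5 cis to C1 as the bicycle demands); they are consistent and are used unchanged. The target is (1R,5R,7S,8R).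

Remarks on design:
- The isobutyryl ketone has an α-hydrogen, so the regiochemistry of enol ether formation is not automatic; it rests on allylic strain (step 9).
- The ynoyl chloride is made from its lithium salt so that no HCl meets the ynol ether (step 8).
- Ring A is entered by a catalytic asymmetric step so that a single enantiomer results (step 1).
- The O-ethyl group is kept because ethoxyethyne is readily bought; its slower SN2 cleavage is dealt with in step 11.

Assumption: 5-methylhex-4-enal (1) is taken as a catalogue compound; otherwise it is one Claisen rearrangement step from the vinyl ether of 2-methylbut-3-en-2-ol.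

**Route**

Step 1
Reactants: 1 5-methylhex-4-enal; 2 but-3-en-2-one
Product: 3 (R)-2-(3-methylbut-2-enyl)-5-oxohexanal
Conditions: (R)-2-[methoxy(diphenyl)methyl]pyrrolidine (5 mol %), ethyl 3,4-dihydroxybenzoate (20 mol %), neat, 4 °C
Reagents that add atoms: none
Why: Enamine-catalysed asymmetric Michael addition: the anti E-enamine of 1 is shielded on one face by the methoxydiphenylmethyl group of the (R)-catalyst and adds to 2 through the open face, which should set the future C7 centre as R under catalyst control.

Step 2
Reactants: 3 (R)-2-(3-methylbut-2-enyl)-5-oxohexanal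
Product: 4 (R)-4-(3-methylbut-2-enyl)cyclohex-2-en-1-one
Conditions: KOH (0.1 M aq), n-Bu4NOH (cat.), THF/Et2O, reflux
Reagents that add atoms: none
Why: Base-mediated intramolecular aldol condensation of the methyl ketone onto the aldehyde (the ring-closing half of a Robinson annulation) is the standard way from 2-alkyl-5-oxohexanals to 4-alkylcyclohexenones, and ring closure should outpace enolisation of the aldehyde so that the C7 centre is kept.

Step 3
Reactants: 4 (R)-4-(3-methylbut-2-enyl)cyclohex-2-en-1-one
Product: 6 (R)-3-methyl-4-(3-methylbut-2-enyl)cyclohex-2-en-1-one, via trimethylsilyl enol ether 5 (not isolated)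
Conditions: MeMgBr, CuBr·SMe2 (10 mol %), TMSCl, THF, −78 → −40 °C; crude 5: Pd(OAc)2 (10 mol %), O2, DMSO, rt
Reagents that add atoms: methylmagnesium bromide, C[Mg]Br
Why: Copper-catalysed conjugate addition of the methyl Grignard reagent with silyl trapping gives the enol ether regiospecifically and Saegusa–Ito dehydrogenation returns the enone with the methyl group on the β-carbon; the methyl-bearing carbon ends sp2, so the only stereocentre (C7) is not involved.

Step 4
Reactants: 6 (R)-3-methyl-4-(3-methylbut-2-enyl)cyclohex-2-en-1-one; 7 5-bromo-2-methylpent-2-ene; 8 2-methylpropanal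
Product: 11 (3R,4R)-2-(1-hydroxy-2-methylpropyl)-3-methyl-3-(4-methylpent-3-enyl)-4-(3-methylbut-2-enyl)cyclohexan-1-one (mixture at C2 and at the carbinol carbon), via Grignard reagent 9 (not isolated), via bromomagnesium enolate 10 (not isolated)
Conditions: 7, Mg, THF; then CuBr·SMe2 (20 mol %), 6, THF, −40 → −10 °C; then 8, −78 °C
Reagents that add atoms: none
Why: Copper-catalysed Grignard conjugate addition to the 4-substituted enone takes place anti to the neighbouring prenyl group, which sets quaternary C8 (homoprenyl trans to prenyl, methyl cis) under substrate control, and the regiospecific magnesium enolate is then trapped at C1 in an aldol addition with 8, the two carbinol-type centres formed there being removed again in steps 5 and 8.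

Step 5
Reactants: 11 aldol adduct
Product: 12 (3R,4R)-3-methyl-3-(4-methylpent-3-enyl)-4-(3-methylbut-2-enyl)-2-(2-methylpropanoyl)cyclohexan-1-one (largely the chelated enol)
Conditions: DMP, NaHCO3, CH2Cl2, 0 °C → rt
Reagents that add atoms: none
Why: Dess–Martin oxidation of a β-hydroxy ketone to the 1,3-diketone under buffered conditions, which avoids retro-aldol cleavage and touches neither the trisubstituted alkenes nor C7 and C8.

Step 6
Reactants: 12 ring A 1,3-diketone; 13 1-bromo-3-methylbut-2-ene
Product: 14 (3R,4S)-3-methyl-3-(4-methylpent-3-enyl)-4,6-bis(3-methylbut-2-enyl)-2-(2-methylpropanoyl)cyclohexan-1-one (C6 epimers; enolised)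
Conditions: LiN(i-Pr)2 (2.2 equiv), THF, −78 → 0 °C; then 13, −78 → 0 °C
Reagents that add atoms: none
Why: γ-Alkylation of a 1,3-diketone dianion: after enolate formation the second deprotonation should occur at the ring methylene C5 and not at the hindered isopropyl methine, and the more basic terminal carbanion is the one alkylated by the allylic bromide; the C5 centre is formed without control and is erased in step 9.

Step 7
Reactants: 15 ethoxyethyne
Product: 17 lithium 3-ethoxyprop-2-ynoate, via (ethoxyethynyl)lithium 16 (not isolated)
Conditions: n-BuLi, THF, −78 °C; CO2 (g), −78 °C → rt; evaporation, pentane trituration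
Reagents that add atoms: n-butyllithium, CCCC[Li]; carbon dioxide, O=C=O
Why: Deprotonation of the terminal alkoxyalkyne and carboxylation of the lithium acetylide is standard acetylide chemistry, and keeping the product as its lithium salt avoids the free acid, which would add water or HX across the electron-rich triple bond.

Step 8
Reactants: 14 C5-prenylated 1,3-diketone; 17 lithium 3-ethoxyprop-2-ynoate
Product: 20 (2S,3R,4S)-2-(3-ethoxyprop-2-ynoyl)-3-methyl-3-(4-methylpent-3-enyl)-4,6-bis(3-methylbut-2-enyl)-2-(2-methylpropanoyl)cyclohexan-1-one (C6 epimers), via 3-ethoxyprop-2-ynoyl chloride 18 (not isolated), via chloromagnesium diketonate 19 (not isolated)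
Conditions: 17, (COCl)2 (1.0 equiv), CH2Cl2, −20 °C; separately 14, i-PrMgCl (1.0 equiv), THF, −20 °C; acid chloride solution added to the enolate, −78 → 0 °C
Reagents that add atoms: none
Why: C-Acylation of a chelated magnesium 1,3-diketonate with an acid chloride (Claisen-type acylation of the kind used for magnesium alkylmalonates), in which chelation ties up both oxygens so that carbon is acylated; the acid chloride is made from the lithium salt without HCl, and it should approach C1 anti to the axial C8 methyl group, so that the propynoyl group ends axial and cis to the homoprenyl chain (C1 set under substrate control).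

Step 9
Reactants: 20 C1-quaternary triketone
Product: 21 tert-butyl{[(4S,5R,6R)-6-(3-ethoxyprop-2-ynoyl)-5-methyl-5-(4-methylpent-3-enyl)-2,4-bis(3-methylbut-2-enyl)-6-(2-methylpropanoyl)cyclohex-1-en-1-yl]oxy}dimethylsilane (the C9–C5 silyl enol ether)
Conditions: TBSOTf, i-Pr2NEt, CH2Cl2, −78 → 0 °C
Reagents that add atoms: tert-butyldimethylsilyl trifluoromethanesulfonate, CC(C)(C)[Si](C)(C)OS(=O)(=O)C(F)(F)F
Why: Soft enolisation and O-silylation: because C1 is quaternary the ring ketone C9 can enolise only toward C5, the isobutyryl ketone would have to form a tetrasubstituted enol ether with severe allylic strain against C1, the ynone has no α-hydrogen and the hindered amine does not add to it, so one regioisomer is expected and the mixed C5 configuration disappears.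

Step 10
Reactants: 21 ring A silyl enol ether carrying the isobutyryl and 3-ethoxypropynoyl groups on C1
Product: 22 (1R,5R,7S,8R)-4-ethoxy-8-methyl-8-(4-methylpent-3-enyl)-5,7-bis(3-methylbut-2-enyl)-1-(2-methylpropanoyl)bicyclo[3.3.1]non-3-ene-2,9-dione
Conditions: Ph3PAuNTf2 (5 mol %), i-PrOH (1.2 equiv), dry CH2Cl2, 0 °C → rt
Reagents that add atoms: none
Why: Proposed new method: Ph3PAuNTf2 (monovalent gold) binds the C3≡C4 triple bond, which the C2 carbonyl and the ethoxy group polarise in the same sense, so that C4 becomes an oxocarbenium-like electrophile; the enol ether carbon C5 attacks C4 anti to gold, the silyloxocarbenium ion formed at C9 hands its silyl group to 2-propanol, and protonation of the C3–Au bond releases the vinylogous ester and the catalyst. The closest known reaction type is the monovalent-gold-catalysed 6-endo-dig carbocyclisation of cyclic silyl enol ethers onto tethered alkynes and ynones that gives bicyclo[3.3.1]nonenones; an alkoxy-substituted ynone terminus has not been shown. Ring B (C1, C2, C3, C4, C5, C9) closes in the 6-endo-dig mode. The new stereocentre C5 is controlled by the tether: the propynoyl group is axial on C1 and reaches only the face of C5 on its own side, so C4 ends axial and the prenyl group equatorial. The step needs attack at C4 and not 5-exo attack at C3, and attack through carbon and not oxygen; the first is secured by the double polarisation of the alkyne, the second by the silyl cap on the enol oxygen and by the axial ynone standing perpendicular to the C9–O bond.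

Step 11
Reactants: 22 O-ethyl vinylogous ester
Product: 23 (1R,5R,7S,8R)-4-hydroxy-8-methyl-8-(4-methylpent-3-enyl)-5,7-bis(3-methylbut-2-enyl)-1-(2-methylpropanoyl)bicyclo[3.3.1]non-3-ene-2,9-dione (target)
Conditions: LiCl (10 equiv), degassed DMSO, 130 °C; aq. NH4Cl
Reagents that add atoms: none
Why: Krapcho-type SN2 dealkylation: chloride attacks the O-ethyl carbon and releases the vinylogous carboxylate, which is protonated on work-up to the enolised diketone; chloride does not add to the carbonyl groups around C1, so no retro-Claisen cleavage is expected, the temperature is higher than for a methyl ether because displacement at ethyl is slower, and no stereocentre is touched.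

**Compound list**

1 | 5-methylhex-4-enal | CC(C)=CCCC=O | starting material
2 | but-3-en-2-one | CC(=O)C=C | starting material
3 | (R)-2-(3-methylbut-2-enyl)-5-oxohexanal | CC(C)=CC[C@@H](CCC(C)=O)C=O | intermediate
4 | (R)-4-(3-methylbut-2-enyl)cyclohex-2-en-1-one | CC(C)=CC[C@H]1CCC(=O)C=C1 | intermediate
5 | trimethyl{[(3R,4R)-3-methyl-4-(3-methylbut-2-enyl)cyclohex-1-en-1-yl]oxy}silane | CC(C)=CC[C@H]1CCC(O[Si](C)(C)C)=C[C@@H]1C | intermediate
6 | (R)-3-methyl-4-(3-methylbut-2-enyl)cyclohex-2-en-1-one | CC(C)=CC[C@H]1CCC(=O)C=C1C | intermediate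
7 | 5-bromo-2-methylpent-2-ene | CC(C)=CCCBr | starting material
8 | 2-methylpropanal | CC(C)C=O | starting material
9 | (4-methylpent-3-enyl)magnesium bromide | CC(C)=CCC[Mg]Br | intermediate
10 | bromomagnesium enolate (toward C2) of 3-methyl-3-(4-methylpent-3-enyl)-4-(3-methylbut-2-enyl)cyclohexanone | CC(C)=CCC[C@]1(C)[C@@H](CC=C(C)C)CCC(O[Mg]Br)=C1 | intermediate
11 | (3R,4R)-2-(1-hydroxy-2-methylpropyl)-3-methyl-3-(4-methylpent-3-enyl)-4-(3-methylbut-2-enyl)cyclohexan-1-one (mixture at C2 and carbinol carbon) | CC(C)=CCC[C@]1(C)[C@@H](CC=C(C)C)CCC(=O)C1C(O)C(C)C | intermediate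
12 | (3R,4R)-3-methyl-3-(4-methylpent-3-enyl)-4-(3-methylbut-2-enyl)-2-(2-methylpropanoyl)cyclohexan-1-one (enolised at C2) | CC(C)=CCC[C@]1(C)[C@@H](CC=C(C)C)CCC(=O)C1C(=O)C(C)C | intermediate
13 | 1-bromo-3-methylbut-2-ene | CC(C)=CCBr | starting material
14 | (3R,4S)-3-methyl-3-(4-methylpent-3-enyl)-4,6-bis(3-methylbut-2-enyl)-2-(2-methylpropanoyl)cyclohexan-1-one (C6 epimers, enolised at C2) | CC(C)=CCC[C@]1(C)[C@@H](CC=C(C)C)CC(CC=C(C)C)C(=O)C1C(=O)C(C)C | intermediate
15 | ethoxyethyne | CCOC#C | starting material
16 | (ethoxyethynyl)lithium | CCOC#C[Li] | intermediate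
17 | lithium 3-ethoxyprop-2-ynoate | CCOC#CC(=O)[O-].[Li+] | intermediate
18 | 3-ethoxyprop-2-ynoyl chloride | CCOC#CC(Cl)=O | intermediate
19 | chloromagnesium 1,3-diketonate of 14 | CC(C)=CCC[C@]1(C)[C@@H](CC=C(C)C)CC(CC=C(C)C)C(=O)C1=C(O[Mg]Cl)C(C)C | intermediate
20 | (2S,3R,4S)-2-(3-ethoxyprop-2-ynoyl)-3-methyl-3-(4-methylpent-3-enyl)-4,6-bis(3-methylbut-2-enyl)-2-(2-methylpropanoyl)cyclohexan-1-one (C6 epimers) | CC(C)=CCC[C@]1(C)[C@@H](CC=C(C)C)CC(CC=C(C)C)C(=O)[C@]1(C(=O)C(C)C)C(=O)C#COCC | intermediate
21 | tert-butyl{[(4S,5R,6R)-6-(3-ethoxyprop-2-ynoyl)-5-methyl-5-(4-methylpent-3-enyl)-2,4-bis(3-methylbut-2-enyl)-6-(2-methylpropanoyl)cyclohex-1-en-1-yl]oxy}dimethylsilane | CC(C)=CCC[C@]1(C)[C@@H](CC=C(C)C)CC(CC=C(C)C)=C(O[Si](C)(C)C(C)(C)C)[C@]1(C(=O)C(C)C)C(=O)C#COCC | intermediate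
22 | (1R,5R,7S,8R)-4-ethoxy-8-methyl-8-(4-methylpent-3-enyl)-5,7-bis(3-methylbut-2-enyl)-1-(2-methylpropanoyl)bicyclo[3.3.1]non-3-ene-2,9-dione | CC(C)=CCC[C@]1(C)[C@@H](CC=C(C)C)C[C@@]2(CC=C(C)C)C(=O)[C@]1(C(=O)C(C)C)C(=O)C=C2OCC | intermediate
23 | (1R,5R,7S,8R)-4-hydroxy-8-methyl-8-(4-methylpent-3-enyl)-5,7-bis(3-methylbut-2-enyl)-1-(2-methylpropanoyl)bicyclo[3.3.1]non-3-ene-2,9-dione | CC(C)=CCC[C@]1(C)[C@@H](CC=C(C)C)C[C@@]2(CC=C(C)C)C(=O)[C@]1(C(=O)C(C)C)C(=O)C=C2O | target

**Count**

Total steps: 11. Longest linear sequence: 10 (steps 1–6 and 8–11; step 7 is a one-step branch).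

**Steps most likely to fail**

1. Step 10 (gold closure onto the alkoxy-ynone). What may go wrong: the alcohol or adventitious water adds to the gold-activated ynol ether faster than C5 does, the ring closes through oxygen instead of carbon, or the push–pull alkyne binds gold too weakly for turnover. The fallback uses known chemistry, leaves the route at 14 and comes back at 23. 14 would be C-acylated as in step 8 with 3-(trimethylsilyl)prop-2-ynoyl chloride (from the commercial acid and (COCl)2) to give the C-silyl ynone triketone F1. TBSOTf/i-Pr2NEt would give its C9–C5 silyl enol ether F2. The alkynyl silane would be cleaved (Na2B4O7, aqueous MeOH) to the terminal ynone enol ether F3. Ph3PAuNTf2 with 2-propanol would then effect the established 6-endo-dig closure of a silyl enol ether onto a plain ynone, giving the bicyclic enone F4. Nucleophilic epoxidation (t-BuOOH, DBU) from the face on the C9 side would give the epoxy ketone F5. Pd(PPh3)4/dppe would isomerise the α,β-epoxy ketone to the 1,3-diketone, which is 23.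

2. Step 8 (C-acylation at C1). What may go wrong: acylation at oxygen instead of the crowded carbon, approach from the methyl-bearing face, or loss of the acid chloride before it reacts. The fallback leaves at 14 and comes back at 20. 14 would be O-acylated on purpose (18, 2,6-lutidine, CH2Cl2, −78 °C) to the enol ester F6. F6 would then be rearranged with catalytic 4-(pyrrolidin-1-yl)pyridine in a Steglich-type 1,3 O-to-C acyl migration through an acylpyridinium/enolate ion pair, giving 20. The C-acyl isomer should be the thermodynamic product because the enol ester is a vinylogous anhydride.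

3. Step 11 (cleavage of the ethyl ether). What may go wrong: displacement at the ethyl carbon is slow enough that thermal degradation of the polyprenylated product competes. The fallback leaves at 22 and comes back at 23. Acid-catalysed exchange of the vinylogous ester with allyl alcohol (PPTS, benzene, removal of ethanol) would give the O-allyl vinylogous ester F7; allylation of either enol oxygen converges. Pd(PPh3)4 with morpholine would then remove the allyl group at room temperature (Tsuji–Trost deallylation) to give 23.

Further compounds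

F1 | step 10 | C1-[3-(trimethylsilyl)prop-2-ynoyl] analogue of triketone 20 | CC(C)=CCC[C@]1(C)[C@@H](CC=C(C)C)CC(CC=C(C)C)C(=O)[C@]1(C(=O)C(C)C)C(=O)C#C[Si](C)(C)C
F2 | step 10 | C9–C5 tert-butyldimethylsilyl enol ether of F1 | CC(C)=CCC[C@]1(C)[C@@H](CC=C(C)C)CC(CC=C(C)C)=C(O[Si](C)(C)C(C)(C)C)[C@]1(C(=O)C(C)C)C(=O)C#C[Si](C)(C)C
F3 | step 10 | C9–C5 tert-butyldimethylsilyl enol ether with a C1 prop-2-ynoyl group (terminal ynone) | CC(C)=CCC[C@]1(C)[C@@H](CC=C(C)C)CC(CC=C(C)C)=C(O[Si](C)(C)C(C)(C)C)[C@]1(C(=O)C(C)C)C(=O)C#C
F4 | step 10 | (1R,5R,7S,8R)-configured bicyclo[3.3.1]non-3-ene-2,9-dione lacking the C4 oxygen (C3=C4 enone) | CC(C)=CCC[C@]1(C)[C@@H](CC=C(C)C)C[C@@]2(CC=C(C)C)C(=O)[C@]1(C(=O)C(C)C)C(=O)C=C2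
F5 | step 10 | 3,4-epoxide of F4, oxygen on the face syn to C9 | CC(C)=CCC[C@]1(C)[C@@H](CC=C(C)C)C[C@@]2(CC=C(C)C)C(=O)[C@]1(C(=O)C(C)C)C(=O)[C@@H]3O[C@H]23
F6 | step 8 | enol ester of 14 (3-ethoxyprop-2-ynoate on the C9 enol oxygen) | CC(C)=CCC[C@]1(C)[C@@H](CC=C(C)C)CC(CC=C(C)C)C(OC(=O)C#COCC)=C1C(=O)C(C)C
F7 | step 11 | O-allyl vinylogous ester (4-allyloxy analogue of 22) | CC(C)=CCC[C@]1(C)[C@@H](CC=C(C)C)C[C@@]2(CC=C(C)C)C(=O)[C@]1(C(=O)C(C)C)C(=O)C=C2OCC=C
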